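Readings and results are calculated for substances that don't exist; the scatter is artificial.

We count turnovers.

| setting | zeta | alpha | flask |
|---|---|---|---|
| substrate | 0.20 M (in portions, 4) | 0.20 M (in portions, 4) | 0.20 M (in portions, 4) |
| partner | 0.20 M | 0.20 M | 0.200 M |
| protic impurity | 0.020 M | 0.013 M | 0.0200 M |
| free catalyst | 1 mM | 1 mM | 1.0 mM |
| remark | the very flask that is asked about, followed so far; portions every 30 s | run made earlier; portions every 30 s | the portions of substrate follow each other after 30 s, the first at the start |
| time |  |  | 30 min |

| run | time / min | product / % |
|---|---|---|
| zeta | 0.500 | 17.4 |
| zeta | 1.00 | 34.5 |
| zeta | 1.33 | 46.6 |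
| zeta | 2.00 | 66.3 |
| zeta | 2.50 | 77.3 |
| alpha | 2.50 | 80.1 |
| alpha | 8.00 | 93.3 |
| alpha | 15.0 | 95.0 |
| alpha | 20.0 | 93.3 |
| alpha | 30.0 | 94.8 |

(each reading ± 1 percentage point)

- what was read earlier has a scatter of 1 percentage point, one standard deviation
- the reaction counts as stopped when no species that holds the substrate changes by six tenths of a point or more over the second half of the time

- at 30 min, what has stopped the reaction, if anything has (all of the substrate has reacted / the partner has run out first / no working catalyst is left / it is still moving)
- amount of product at 30 min, in percent of the substrate charged

We assume that each product costs one partner and that each protic impurity destroys one partner. For the flask, charged [partner] less charged [protic impurity], divided by charged [free catalyst], gives 180. This is the turnover allowance, the turnovers per catalyst that the partner can pay for. The substrate offers 200, more than the allowance. So in our reckoning the partner is the limiting reagent, and the flask's product ceiling is 90.0%.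

The alpha run tests this. Its ceiling by the same count is 93.5%, and its readings from 8.00 min onward average 94.1%.

The zeta run is this flask followed so far. It reads 34.5% at 1.00 min, a pace of 69.0 min⁻¹ per catalyst. At that pace the allowance lasts 2.61 min, far less than 30 min, so we expect the flask to have stopped by then.

We commit to 90.0%, with the partner out first. The weak link is the impurity's target: the alpha plateau shows a loss, not who bears it.

The forecast says 90.5%, close to our ceiling, but it names a different stop: all of the substrate has reacted. Its ground is that the “impurity seems to destroy substrate about one-for-one”.

The flask gives 90.0% at 30 min, and the stop is this: the partner has run out first.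

catalyst intermediate D → free catalyst + product (k = 10.7 s⁻¹); partner + catalyst intermediate B → catalyst intermediate C (k = 25.0 M⁻¹ s⁻¹); catalyst intermediate C → by-product + catalyst intermediate D (k = 12.0 s⁻¹); substrate + free catalyst → catalyst intermediate A (k = 70.1 M⁻¹ s⁻¹); catalyst intermediate A → catalyst intermediate B (k = 443 s⁻¹); partner + protic impurity → quenched reagent (k = 6.99 M⁻¹ s⁻¹) The weak link can now be reforged. At 30 min the flask holds 0% of its partner and 9.5% of its substrate, and quenched reagent stands at 0.0200 M, matching the charge of protic impurity. By the equations, each quenched reagent took one partner with one protic impurity. A neighbour flask carries 0.34 M of partner, with the other charges as here. Its allowance is 320, above the substrate's 200, so the reckoning has substrate ending first, with 35.3% of the partner over. That neighbour gives 100% product and keeps 35% of its partner.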